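**Plan**

- Retrosynthesis (flavone numbering, ring B primed): the C5 hydroxyl is unmasked last from a C5 methyl ether, and the C3 methoxy group is traced back to C3–H of a 5,6,7,8,3'-pentamethoxyflavone.
- Ring C of that flavone is then cut at C4a–C4, C4–C3 and O1–C2. The C4 carbonyl carbon lies between C4a of ring A and C3, and O1 sits on the neighbouring ring A carbon, so CO can supply C4 while joining an ortho-iodophenol to an arylalkyne.
- Forward: ring A is carried intact from 1,2,3,4-tetramethoxybenzene (formylation, Dakin oxidation, iodination) and ring B from 3-ethynylanisole. Ring C is the only ring formed, in step 4.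
- Endgame: C3 oxygenation by lithiation–borylation–oxidation, O-methylation, then chelation-controlled cleavage of the C5 methyl ether.
- Stereochemistry: the target has no stereocentre and no stereogenic double bond, so nothing has to be controlled.

Key step: step 4

**Route**

Step 1
Reactants: 1 1,2,3,4-tetramethoxybenzene
Product: 3 2,3,4,5-tetramethoxybenzaldehyde, via iminium salt 2 (not isolated)
Conditions: POCl3, DMF, 0 → 80 °C; then ice/H2O
Reagents that add atoms: N,N-dimethylformamide CN(C)C=O; water O
Why: Vilsmeier–Haack formylation, in which the chloroiminium ion attacks one of the two equivalent free positions of 1 (each ortho to one methoxy group and para to another) and aqueous hydrolysis of iminium salt 2 releases the aldehyde.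

Step 2
Reactants: 3 2,3,4,5-tetramethoxybenzaldehyde
Product: 5 2,3,4,5-tetramethoxyphenol, via aryl formate 4 (not isolated)
Conditions: 30% H2O2, H2SO4 (cat.), MeOH, rt
Reagents that add atoms: hydrogen peroxide OO
Why: Acid-mediated Dakin oxidation, in which the electron-rich aryl group (ortho and para methoxy groups) migrates to oxygen in a Baeyer–Villiger-type shift and aryl formate 4 is methanolysed in the same flask.

Step 3
Reactants: 5 2,3,4,5-tetramethoxyphenol
Product: 6 2-iodo-3,4,5,6-tetramethoxyphenol
Conditions: NIS, MeCN, 0 °C, dark
Reagents that add atoms: N-iodosuccinimide O=C1CCC(=O)N1I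
Why: Electrophilic aromatic iodination at the only unsubstituted ring carbon of 5, which is ortho to the hydroxyl group, under mild conditions chosen to avoid oxidation of the electron-rich phenol.

Step 4
Reactants: 6 2-iodo-3,4,5,6-tetramethoxyphenol; 7 3-ethynylanisole; 8 carbon monoxide
Product: 11 5,6,7,8-tetramethoxy-2-(3-methoxyphenyl)chromen-4-one, via ynone 9 (not isolated), via enaminone 10 (not isolated)
Conditions: PdCl2(PPh3)2 (5 mol%), CO (20 atm), Et2NH, 120 °C, autoclave
Reagents that add atoms: none
Why: Zerovalent palladium formed in situ from PdCl2(PPh3)2 inserts into the C–I bond of 6, CO inserts to give the aroyl complex of divalent palladium, and amine-assisted transfer of the alkynyl group of 7 followed by reductive elimination gives ynone 9, which sets the C4a–C4 and C4–C3 bonds. Diethylamine then adds to 9 in a conjugate sense to give enaminone 10, and the phenol oxygen displaces the amine at C2 by addition–elimination, which sets the O1–C2 bond. The closest known reaction type is the palladium-catalysed carbonylative Sonogashira coupling of ortho-iodophenols and terminal alkynes with in situ cyclisation to flavones. Ring C closes in a 6-endo-trig oxa-Michael addition–elimination on 10 in preference to the 5-exo-dig attack on 9 that would lead to an aurone, and no stereocentre is formed. The step needs carbonylation to outrun direct alkynylation (which would end in a 2-arylbenzofuran) and six- over five-membered closure; the copper-free conditions, the CO pressure and the electron-rich aryl group of 6, which migrates readily to CO, secure the first, and the secondary amine as solvent secures the second. The site of ring fusion is not in question because iodine sits on the only carbon of 6 next to the hydroxyl group.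

Step 5
Reactants: 11 5,6,7,8-tetramethoxy-2-(3-methoxyphenyl)chromen-4-one
Product: 14 3-hydroxy-5,6,7,8-tetramethoxy-2-(3-methoxyphenyl)chromen-4-one, via 3-lithioflavone 12 (not isolated), via boronate 13 (not isolated)
Conditions: LDA, THF, −78 °C; B(OMe)3, −78 → 0 °C; AcOH, 30% H2O2, 0 °C → rt
Reagents that add atoms: hydrogen peroxide OO
Why: Lithiation–borylation–oxidation, in which LDA removes the C3 proton next to the C4 carbonyl (a known mode of flavone metalation), B(OMe)3 traps the vinyllithium, and peroxide converts the C–B bond into C–O by 1,2-migration.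

Step 6
Reactants: 14 3-hydroxy-5,6,7,8-tetramethoxy-2-(3-methoxyphenyl)chromen-4-one
Product: 15 3,5,6,7,8-pentamethoxy-2-(3-methoxyphenyl)chromen-4-one
Conditions: MeI, K2CO3, acetone, reflux
Reagents that add atoms: iodomethane CI
Why: Williamson ether synthesis on the acidic 3-hydroxyl group, the only free OH in 14.

Step 7
Reactants: 15 3,5,6,7,8-pentamethoxy-2-(3-methoxyphenyl)chromen-4-one
Product: 17 emmaosunin (5-hydroxy-3,6,7,8-tetramethoxy-2-(3-methoxyphenyl)chromen-4-one), via boron chelate 16 (not isolated)
Conditions: BCl3 (1.5 equiv), CH2Cl2, −78 → 0 °C; then H2O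
Reagents that add atoms: none
Why: Chelation-controlled Lewis-acid ether cleavage, in which BCl3 bridges the C4 carbonyl and the peri C5 methoxy oxygen in a six-membered chelate, chloride removes that methyl group, and water hydrolyses boron chelate 16 to the hydrogen-bonded C5 hydroxyl, while the C3 methoxy group (five-membered chelate only) and the remaining ethers should survive at low temperature with a small excess of reagent.

**Compound list**

1 | 1,2,3,4-tetramethoxybenzene | COc1ccc(OC)c(OC)c1OC | starting material
2 | N,N-dimethyl-(2,3,4,5-tetramethoxyphenyl)methaniminium dichlorophosphate | COc1cc(C=[N+](C)C)c(OC)c(OC)c1OC.[O-]P(=O)(Cl)Cl | intermediate (not isolated)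
3 | 2,3,4,5-tetramethoxybenzaldehyde | COc1cc(C=O)c(OC)c(OC)c1OC | intermediate
4 | 2,3,4,5-tetramethoxyphenyl formate | COc1cc(OC=O)c(OC)c(OC)c1OC | intermediate (not isolated)
5 | 2,3,4,5-tetramethoxyphenol | COc1cc(O)c(OC)c(OC)c1OC | intermediate
6 | 2-iodo-3,4,5,6-tetramethoxyphenol | COc1c(O)c(I)c(OC)c(OC)c1OC | intermediate
7 | 3-ethynylanisole | COc1cccc(C#C)c1 | starting material
8 | carbon monoxide | [C-]#[O+] | starting material
9 | 1-(2-hydroxy-3,4,5,6-tetramethoxyphenyl)-3-(3-methoxyphenyl)prop-2-yn-1-one | COc1cccc(C#CC(=O)c2c(O)c(OC)c(OC)c(OC)c2OC)c1 | intermediate (not isolated)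
10 | 3-(diethylamino)-1-(2-hydroxy-3,4,5,6-tetramethoxyphenyl)-3-(3-methoxyphenyl)prop-2-en-1-one (drawn as the E isomer; the push-pull double bond should isomerise readily, so its geometry does not matter for ring closure) | CCN(CC)/C(c1cccc(OC)c1)=C/C(=O)c1c(O)c(OC)c(OC)c(OC)c1OC | intermediate (not isolated)
11 | 5,6,7,8-tetramethoxy-2-(3-methoxyphenyl)chromen-4-one | COc1cccc(-c2cc(=O)c3c(OC)c(OC)c(OC)c(OC)c3o2)c1 | intermediate
12 | 3-lithio-5,6,7,8-tetramethoxy-2-(3-methoxyphenyl)chromen-4-one | [Li]c1c(-c2cccc(OC)c2)oc2c(OC)c(OC)c(OC)c(OC)c2c1=O | intermediate (not isolated)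
13 | dimethyl [5,6,7,8-tetramethoxy-2-(3-methoxyphenyl)-4-oxochromen-3-yl]boronate | COB(OC)c1c(-c2cccc(OC)c2)oc2c(OC)c(OC)c(OC)c(OC)c2c1=O | intermediate (not isolated)
14 | 3-hydroxy-5,6,7,8-tetramethoxy-2-(3-methoxyphenyl)chromen-4-one | COc1cccc(-c2oc3c(OC)c(OC)c(OC)c(OC)c3c(=O)c2O)c1 | intermediate
15 | 3,5,6,7,8-pentamethoxy-2-(3-methoxyphenyl)chromen-4-one | COc1cccc(-c2oc3c(OC)c(OC)c(OC)c(OC)c3c(=O)c2OC)c1 | intermediate
16 | 5-(dichloroboranyloxy)-3,6,7,8-tetramethoxy-2-(3-methoxyphenyl)chromen-4-one (boron also held by the C4 carbonyl oxygen) | COc1cccc(-c2oc3c(OC)c(OC)c(OC)c(OB(Cl)Cl)c3c(=O)c2OC)c1 | intermediate (not isolated)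
17 | emmaosunin, 5-hydroxy-3,6,7,8-tetramethoxy-2-(3-methoxyphenyl)chromen-4-one | COc1cccc(-c2oc3c(OC)c(OC)c(OC)c(O)c3c(=O)c2OC)c1 | target

**Count**

Total steps: 7. Longest linear sequence: 7 steps (1 → 17); 7 and 8 enter at step 4.

**Steps most likely to fail**

Step 4. Oxidative addition at the electron-rich C–I bond, flanked by a hydroxyl and a methoxy group, may be slow. Alkynylation without CO uptake, five-membered ring closure or alkyne oligomerisation could then compete. The fallback builds ring C by the chalcone route and sets out from phenol 5. C-acetylation at its one free ring position with AcOH and BF3·OEt2 (Friedel–Crafts/Fries type) would give 1-(2-hydroxy-3,4,5,6-tetramethoxyphenyl)ethanone F1. Claisen–Schmidt condensation with commercial 3-methoxybenzaldehyde (KOH, EtOH) would give the chalcone (E)-1-(2-hydroxy-3,4,5,6-tetramethoxyphenyl)-3-(3-methoxyphenyl)prop-2-en-1-one F2. Oxidative cyclisation with catalytic I2 in DMSO at about 130 °C would then close ring C and rejoin the route at flavone 11.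

Step 5. Deprotonation at C3 may be incomplete or misdirected: the amide base could add at C2 and open the pyranone, or ring B could be metalated. The boronate could also lose boron to a proton before it is oxidised. The fallback oxidises the C2–C3 double bond directly and sets out from flavone 11. Epoxidation with dimethyldioxirane in acetone/CH2Cl2 at 0 °C would give 2,3-epoxy-5,6,7,8-tetramethoxy-2-(3-methoxyphenyl)chroman-4-one F3 (racemic, oxirane necessarily cis-fused). Treatment with catalytic TsOH in CH2Cl2 would open the oxirane and, by loss of the C3 proton, give the flavonol, rejoining the route at 14.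

Step 7. Site control in the ether cleavage may be lost: the C3 methoxy group, which also chelates through the carbonyl, or the C6 methoxy group next to the freed hydroxyl could be cleaved as well. The fallback cleaves both chelating ethers on purpose and sets out from 15. An excess of AlBr3 in MeCN would give 3,5-dihydroxy-6,7,8-trimethoxy-2-(3-methoxyphenyl)chromen-4-one F4. One equivalent of MeI with K2CO3 in acetone at room temperature should then methylate only the 3-hydroxyl group, because the 5-hydroxyl group is tied up in the hydrogen bond to the carbonyl and is the least reactive, and this would give target 17.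

**Further compounds**

F1 | step 4 | 1-(2-hydroxy-3,4,5,6-tetramethoxyphenyl)ethanone | CC(=O)c1c(O)c(OC)c(OC)c(OC)c1OC
F2 | step 4 | (E)-1-(2-hydroxy-3,4,5,6-tetramethoxyphenyl)-3-(3-methoxyphenyl)prop-2-en-1-one | COc1cccc(/C=C/C(=O)c2c(O)c(OC)c(OC)c(OC)c2OC)c1
F3 | step 5 | 2,3-epoxy-5,6,7,8-tetramethoxy-2-(3-methoxyphenyl)chroman-4-one (racemic, one enantiomer drawn) | COc1cccc([C@@]23O[C@@H]2C(=O)c2c(OC)c(OC)c(OC)c(OC)c2O3)c1
F4 | step 7 | 3,5-dihydroxy-6,7,8-trimethoxy-2-(3-methoxyphenyl)chromen-4-one | COc1cccc(-c2oc3c(OC)c(OC)c(OC)c(O)c3c(=O)c2O)c1
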